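## The problem

Compound 15 is a profisetinidin-type dimer. A 5-deoxyflavan-3-ol upper unit (rings A, B, C; 7,3',4'-trihydroxy) is bonded from its C4 to C6 of the phloroglucinol ring D of (+)-catechin (rings D, E, F). Of the five stereocentres, lower C2 and C3 (2R,3S) are those of natural catechin and can be bought. Upper C2, C3 and C4 (2R,3R,4S) carry aryl, hydroxyl and aryl on one face of ring C. This all-cis triad is the core difficulty: the usual ionic union of a C4 cation with a nucleophilic flavan gives the 3,4-trans arrangement, and the nucleophilic carbon of a catechin is C8, not C6. The lower stereocentres lie five and six bonds from upper C4 and cannot direct the face at which ring C is built. The triad must therefore be set as a relative unit by the reaction topology and its absolute sense by an external chiral agent; the enantiopure lower unit at least makes the two outcomes separable diastereomers. Seven phenols (two catechols) are sensitive to air and base, the benzylic ether C2–O1 of either pyran can open under acid or strong base with loss of the C2 configuration, and the C4–C6 interflavan bond can be cleaved by acid, so the phenols must stay masked until a final neutral deprotection. The enabling feature is the sequence O1–C8a–C4a–C4 of rings A and C. A phenol oxygen with an ortho benzylic methine is the retron of an o-quinone methide, C4 carries only H and ring D and so maps onto an aldehyde carbon, and the cis C2-aryl/C3-oxygen pair maps onto a Z-enol ester. Ring C is thus a phenol, an aldehyde and a Z-alkene.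

## Retrosynthesis

**Protecting-group cut (15 to 13).** The last bonds made are seven phenolic O–H bonds, two alcohol O–H bonds and the C8–H bond of ring D. Target 15 is traced to diol 14 (all phenols as benzyl ethers, bromine at lower C8) and 14 to diacetate 13. Benzyl is preferred to methyl or silyl because it leaves under neutral hydrogenolysis, which a free catechol-rich dimer tolerates, and the same hydrogenation removes the aryl bromide. Acetate is chosen for the two secondary alcohols because the upper one arrives as an acetate from the ring-forming step and both then leave together by mild methanolysis. The forward steps need only be clean and leave five stereocentres alone.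

**Ring C cut (13 to 5, 8, 9 and 10).** Three bonds of the upper pyran are cut at once: C4–C4a, C3–C4 and O1–C2. C4–C4a is the ortho-hydroxyalkylation of 3-(benzyloxy)phenol 9 by aldehyde 5, templated by phenylboronic acid 10 and arrested as benzodioxaborin 11. C3–C4 and O1–C2 are the two σ bonds of a [4+2] addition of Z-enol acetate 8 to o-quinone methide 12 released from 11. Cutting the interflavan bond alone would need a C4 cation of a finished upper unit and a C6-nucleophilic catechin, which gives 3,4-trans products and attack at C8. Cutting only O1–C2 or only C3–C4 leaves an acyclic stereotriad to be built step by step. The chosen cut removes one ring, three skeletal bonds and three stereocentres. It leaves a commercial phenol, a two-step alkene and an aldehyde that already holds the whole lower unit, with the 4→6 connectivity fixed as its formyl carbon. The forward reaction must meet four demands: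
- attack at the ortho carbon of 9 that is para to the benzyloxy group (C6 of 9; the other free ortho carbon, C2, lies between two oxygens and is more hindered);
- bonding of the acetoxy-bearing alkene carbon to C4;
- an endo, suprafacial course;
- selection of one face of 12.

**Aldehyde cut (5 to 1).** The formyl C–C bond at lower C6 is cut to give acetate 4, the acetyl group to give bromide 3, the C8–Br bond to give tetrabenzyl ether 2, and the benzyl groups to give (+)-catechin 1. Bromine goes first onto the naturally more reactive C8, so the only ring D position left for formylation is C6; this turns the usual C8 preference into a 4→6 link. The same halogen later keeps ring D from acting as a Friedel–Crafts nucleophile toward 12. Each step is a standard aromatic substitution or protection, and the two catechin stereocentres are carried through untouched.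

**Alkene cut (8 to 6).** The enol C–O bond of 8 is cut to give alkyne 7 and acetic acid. A metal-vinylidene hydro-acyloxylation delivers H and OAc trans across the triple bond and so the Z geometry, whereas enol acetylation of the corresponding arylacetaldehyde would favour E-rich mixtures. Alkyne 7 comes from commercial 3,4-bis(benzyloxy)benzaldehyde 6 by one-carbon homologation. The Z geometry must survive, because it becomes the cis C2/C3 relationship.

## Roads not taken

**Alternative 1:** Ring C is cut at C3=C4 after the C3–OH/C4–H pair is exchanged for an alkene. Forward, diene A1 (an aryl 1-arylallyl ether with an ortho 1-arylvinyl group bearing ring D) is closed with the second-generation Grubbs catalyst to 4-aryl-flav-3-ene A2, with loss of ethene.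
- Merits: C2 is set beforehand in a step of its own, so its absolute configuration does not depend on face selection in a cycloaddition. Here this road is better than the chosen plan. The metathesis tolerates ethers and aryl halides.
- Weak points: the 1,1-disubstituted alkene carries a fully substituted, di-ortho-alkoxy aryl ring and is a poor metathesis partner. The step forms one bond and no stereocentre. From A2, hydroboration would add syn and anti to the C2 aryl group, giving the correct C4 but the wrong C3 configuration, so C3 would need oxidation to a ketone between two epimerisable benzylic centres and hydride return.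
- Comparison: four or more operations are needed after a long diene synthesis. The chosen plan sets against the firmer C2 control three bonds, the ring and all three stereocentres in one step, with diastereomer separation as a safety net.

**Alternative 2:** Ring C is cut at O1–C8a. Forward, acyclic alcohol A3 (C2 hydroxyl free, C3 benzyl ether, C4 bearing ring D and a 2-bromo-4-benzyloxyphenyl group) is cyclised with Pd(OAc)2 and a bulky biaryl phosphine by intramolecular C–O coupling to dimer A4.
- Merits: ring closure touches no stereocentre, and all three centres can be set by acyclic, catalyst-controlled reactions with established models. The stereochemical outcome is more predictable than face control in the chosen cycloaddition; this is a real advantage.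
- Weak points: the triad, a methine with two different electron-rich aryl groups next to a differentially protected diol, takes many steps to assemble. The secondary benzylic alkoxide on palladium can undergo β-hydride elimination to a ketone. Oxidative addition to zerovalent palladium must pick the electron-rich ring A bromide over the ring D chloride. The chloride is harder to remove at the end than a bromide.
- Comparison: the linear sequence is much longer. The chosen plan accepts less certain face selection in exchange for convergence and backs it with the separability of the face isomers.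

**Alternative 3:** The lower pyran (ring F) is cut at O1–C2 and C3–C4. Forward, o-hydroxymethylphenol A5, in which ring D already carries the complete upper unit, is dehydrated to an o-quinone methide that adds E-enol acetate A6 to give dimer A7.
- Merits: the cycloaddition is simpler than the chosen one. The methide is unsubstituted, so no C4 centre and no endo/exo question arise; the E-alkene gives the 2,3-trans catechin pattern directly and is easier to obtain pure than Z-alkene 8.
- Weak points: the all-cis upper unit with its C4–aryl bond must already exist, so the hardest problem is moved and not solved. (+)-Catechin is given up as a chiral-pool source, and the lower (2R,3S) centres must be set by face selection remote from the upper centres. Ring D needs one free phenol ortho to the hydroxymethyl group and two benzylated ones, and this differentiation decides 4→6 against 4→8 connectivity.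
- Comparison: the chosen plan uses the same reaction class where it creates the difficult triad and buys the lower stereocentres.

Key step: step 7

Assumption: whichever antipode of the chiral phosphoric acid favours the required face of 12 is taken. The sense of induction cannot be deduced from the substrate, and the choice is made by trial.

## Route

Step 1
Reactants: 1 (+)-catechin, (2R,3S)-2-(3,4-dihydroxyphenyl)chroman-3,5,7-triol
Product: 2 5,7,3',4'-tetra-O-benzyl-(+)-catechin (2R,3S; 3-OH free)
Conditions: BnBr (4.4 equiv), K2CO3, DMF, 0 °C to rt
Reagents that add atoms: benzyl bromide, BrCc1ccccc1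
Why: Williamson ether synthesis; the carbonate deprotonates only the four phenols and not the secondary alcohol, so O-benzylation should stop at the tetra-ether, and no stereocentre is involved.

Step 2
Reactants: 2 5,7,3',4'-tetra-O-benzyl-(+)-catechin
Product: 3 8-bromo-5,7,3',4'-tetra-O-benzyl-(+)-catechin (2R,3S)
Conditions: NBS (1.0 equiv), CH2Cl2, −40 °C to 0 °C
Reagents that add atoms: N-bromosuccinimide, O=C1CCC(=O)N1Br
Why: Electrophilic aromatic bromination; in 5,7-dialkoxyflavans C8 is the more nucleophilic and accessible ring D position, so one equivalent of NBS at low temperature should brominate there and leave C6 free.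

Step 3
Reactants: 3 8-bromo-5,7,3',4'-tetra-O-benzyl-(+)-catechin
Product: 4 3-O-acetyl-8-bromo-5,7,3',4'-tetra-O-benzyl-(+)-catechin (2R,3S)
Conditions: Ac2O, pyridine, DMAP (cat.), CH2Cl2, rt
Reagents that add atoms: acetic anhydride, CC(=O)OC(C)=O
Why: DMAP-catalysed acylation of the secondary alcohol; the acetate shields O3 from the chloroiminium reagent of step 4 and from boron in step 7, and the C3 configuration is untouched.

Step 4
Reactants: 4 3-O-acetyl-8-bromo-5,7,3',4'-tetra-O-benzyl-(+)-catechin
Product: 5 3-O-acetyl-8-bromo-6-formyl-5,7,3',4'-tetra-O-benzyl-(+)-catechin (2R,3S)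
Conditions: POCl3, DMF, ClCH2CH2Cl, 0 °C to 70 °C; then aq NaOAc
Reagents that add atoms: N,N-dimethylformamide, CN(C)C=O; water, O
Why: Vilsmeier–Haack formylation; C6 is the only free position of ring D and is ortho, ortho and para to three ether oxygens, so the chloroiminium ion should attack there despite the flanking benzyloxy groups, and hydrolysis of the iminium salt gives the aldehyde.

Step 5
Reactants: 6 3,4-bis(benzyloxy)benzaldehyde
Product: 7 1,2-bis(benzyloxy)-4-ethynylbenzene
Conditions: dimethyl (1-diazo-2-oxopropyl)phosphonate, K2CO3, MeOH/THF, 0 °C to rt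
Reagents that add atoms: dimethyl (1-diazo-2-oxopropyl)phosphonate, CC(=O)C(=[N+]=[N-])P(=O)(OC)OC
Why: Ohira–Bestmann modification of the Seyferth–Gilbert homologation; methanolysis of the reagent gives the diazomethylphosphonate anion, which olefinates the aldehyde, and loss of N2 with 1,2-hydride shift in the alkylidene carbene gives the terminal alkyne under conditions that spare the benzyl ethers.

Step 6
Reactants: 7 1,2-bis(benzyloxy)-4-ethynylbenzene
Product: 8 (Z)-2-[3,4-bis(benzyloxy)phenyl]ethenyl acetate
Conditions: AcOH (1.5 equiv), Ru(methallyl)2(dppb) (2 mol%), toluene, 50 °C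
Reagents that add atoms: acetic acid, CC(=O)O
Why: Ruthenium-catalysed anti-Markovnikov hydro-acyloxylation of a terminal alkyne; acetate attacks the α carbon of a ruthenium vinylidene and protonolysis of the alkenyl complex places H and OAc trans, giving the Z-enol ester, with the temperature kept low to avoid Z to E isomerisation.

Step 7
Reactants: 5 3-O-acetyl-8-bromo-6-formyl-5,7,3',4'-tetra-O-benzyl-(+)-catechin, 8 (Z)-2-[3,4-bis(benzyloxy)phenyl]ethenyl acetate, 9 3-(benzyloxy)phenol, 10 phenylboronic acid
Product: 13 hepta-O-benzyl 8-bromo dimer diacetate (upper 2R,3R,4S all-cis; lower 2R,3S; upper C4 bonded to lower C6), via benzodioxaborin 11 (not isolated), via o-quinone methide 12 (not isolated)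
Conditions: 5, 9, 10 (1.1 equiv), EtCO2H (0.3 equiv), toluene, reflux, Dean–Stark; evaporate; then 8 (2 equiv), TRIP (10 mol%, one antipode, chosen for the drawn configuration of 13), 4 Å MS, toluene, −20 °C to rt
Reagents that add atoms: none
Why: Proposed new method: the closest known reaction types are the phenylboronic acid-templated three-component chroman synthesis (phenol, aldehyde and alkene through a 4H-1,3,2-benzodioxaborin and its o-quinone methide) and chiral phosphoric acid-catalysed [4+2] additions of o-quinone methides released from o-hydroxybenzhydrols; new here are a β-aryl enol acetate as the 2π partner and a chiral acid (TRIP, the 3,3'-bis(2,4,6-triisopropylphenyl)-BINOL hydrogen phosphate) as the agent that opens the dioxaborin. Mechanism: the mixed aryl boronate of 9 delivers aldehyde 5 to the ortho carbon para to the benzyloxy group through a six-membered boron-bridged transition state, forming C4–C4a and, after loss of water, dioxaborin 11; protonation by the phosphoric acid ionises the doubly benzylic C4–O bond, helped by the para benzyloxy group of ring A and the 2,4,6-trioxygenated ring D, to give E-configured 12 with the chiral phosphate held at O1 by hydrogen bond or through boron, and boron leaves as triphenylboroxine. Ring C closes by an intermolecular inverse-electron-demand hetero-Diels–Alder reaction (a [4+2] six-membered pericyclic closure, not an ionic cyclisation), in which the acetoxy-bearing alkene carbon bonds to C4 and the benzylic carbon to O1, because the 3,4-dialkoxyphenyl group stabilises developing positive charge at C2 far better than the weakly donating acetoxy group would at C3. C2 and C3 are fixed relative to each other by the Z geometry of 8 and suprafacial addition; C4 is fixed relative to them by the E geometry of 12 and the endo orientation of both alkene substituents, which places the outside ring D substituent cis to them and gives the all-cis triad. The absolute sense (2R,3R,4S) is not controlled by the remote catechin centres and must come from the chiral phosphate at O1; since the lower unit is enantiopure, any wrong-face product is a diastereomer of 13 and is removed by chromatography. The step needs ortho-regioselectivity on 9 (secured by the boron template and the para benzyloxy group), protection against Friedel–Crafts capture of 12 (secured by the C8 bromide on ring D and by consuming 9 before 12 is released), and a concerted course (favoured by toluene and low temperature) so that the cis C2/C3 relationship is kept.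

Step 8
Reactants: 13 hepta-O-benzyl 8-bromo dimer diacetate
Product: 14 hepta-O-benzyl 8-bromo dimer diol (upper 2R,3R,4S all-cis with 3-OH; lower 2R,3S with 3-OH)
Conditions: K2CO3 (cat.), MeOH/THF (1:1), rt to 40 °C
Reagents that add atoms: none
Why: Base-catalysed transesterification (methanolysis) of two secondary acetates; the aryl bromide, the benzyl ethers and the five stereocentres are inert to catalytic carbonate in methanol.

Step 9
Reactants: 14 hepta-O-benzyl 8-bromo dimer diol
Product: 15 target dimer, (2R,3R,4S)-2-(3,4-dihydroxyphenyl)-3,7-dihydroxychroman-4-yl bonded through C4 to C6 of (+)-catechin (2R,3S)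
Conditions: H2 (1 atm), Pd(OH)2/C, Et3N (1.1 equiv), THF/MeOH (1:1), rt; filtration under argon
Reagents that add atoms: none
Why: Heterogeneous hydrogenolysis; Pd(OH)2/C should cleave the seven benzylic C–O bonds and reduce the aryl C–Br bond in one operation, while one equivalent of Et3N traps the HBr that could otherwise cleave the interflavan bond or open ring C, and no stereocentre is touched.

## Compound list

1 | (+)-catechin, (2R,3S) | O[C@H]1Cc2c(O)cc(O)cc2O[C@@H]1c1ccc(O)c(O)c1 | starting material
2 | 5,7,3',4'-tetra-O-benzyl-(+)-catechin, (2R,3S) | O[C@H]1Cc2c(OCc3ccccc3)cc(OCc3ccccc3)cc2O[C@@H]1c1ccc(OCc2ccccc2)c(OCc2ccccc2)c1 | intermediate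
3 | 8-bromo-5,7,3',4'-tetra-O-benzyl-(+)-catechin, (2R,3S) | O[C@H]1Cc2c(OCc3ccccc3)cc(OCc3ccccc3)c(Br)c2O[C@@H]1c1ccc(OCc2ccccc2)c(OCc2ccccc2)c1 | intermediate
4 | 3-O-acetyl-8-bromo-5,7,3',4'-tetra-O-benzyl-(+)-catechin, (2R,3S) | CC(=O)O[C@H]1Cc2c(OCc3ccccc3)cc(OCc3ccccc3)c(Br)c2O[C@@H]1c1ccc(OCc2ccccc2)c(OCc2ccccc2)c1 | intermediate
5 | 3-O-acetyl-8-bromo-6-formyl-5,7,3',4'-tetra-O-benzyl-(+)-catechin, (2R,3S) | CC(=O)O[C@H]1Cc2c(OCc3ccccc3)c(C=O)c(OCc3ccccc3)c(Br)c2O[C@@H]1c1ccc(OCc2ccccc2)c(OCc2ccccc2)c1 | intermediate
6 | 3,4-bis(benzyloxy)benzaldehyde | O=Cc1ccc(OCc2ccccc2)c(OCc2ccccc2)c1 | starting material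
7 | 1,2-bis(benzyloxy)-4-ethynylbenzene | C#Cc1ccc(OCc2ccccc2)c(OCc2ccccc2)c1 | intermediate
8 | (Z)-2-[3,4-bis(benzyloxy)phenyl]ethenyl acetate | CC(=O)O/C=C\c1ccc(OCc2ccccc2)c(OCc2ccccc2)c1 | intermediate
9 | 3-(benzyloxy)phenol | Oc1cccc(OCc2ccccc2)c1 | starting material
10 | phenylboronic acid | OB(O)c1ccccc1 | starting material
11 | 7-benzyloxy-2-phenyl-4H-1,3,2-benzodioxaborin bearing at C4 the (2R,3S)-3-O-acetyl-8-bromo-5,7,3',4'-tetra-O-benzylcatechin-6-yl group; both epimers at the dioxaborin C4 | B1(c2ccccc2)Oc2cc(OCc3ccccc3)ccc2C(O1)c1c(OCc2ccccc2)c(Br)c2c(c1OCc1ccccc1)C[C@H](OC(C)=O)[C@@H](c1ccc(OCc3ccccc3)c(OCc3ccccc3)c1)O2 | intermediate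
12 | (E)-o-quinone methide: 3-benzyloxy-6-(arylmethylidene)cyclohexa-2,4-dien-1-one, aryl = (2R,3S)-3-O-acetyl-8-bromo-5,7,3',4'-tetra-O-benzylcatechin-6-yl, aryl anti to the carbonyl | O=C1C=C(OCc2ccccc2)C=C/C1=C\c1c(OCc2ccccc2)c(Br)c2c(c1OCc1ccccc1)C[C@H](OC(C)=O)[C@@H](c1ccc(OCc3ccccc3)c(OCc3ccccc3)c1)O2 | intermediate
13 | (2R,3R,4S)-3-acetoxy-7-benzyloxy-2-[3,4-bis(benzyloxy)phenyl]chroman-4-yl bonded through C4 to C6 of (2R,3S)-3-O-acetyl-8-bromo-5,7,3',4'-tetra-O-benzylcatechin; upper ring C all-cis | c1ccccc1COc1ccc2c(c1)O[C@H](c1ccc(OCc3ccccc3)c(OCc3ccccc3)c1)[C@H](OC(C)=O)[C@@H]2c1c(OCc3ccccc3)c(Br)c2c(c1OCc1ccccc1)C[C@H](OC(C)=O)[C@@H](c1ccc(OCc3ccccc3)c(OCc3ccccc3)c1)O2 | intermediate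
14 | diol of 13: upper (2R,3R,4S) and lower (2R,3S) 3-hydroxyls free, seven benzyl ethers, bromine at lower C8 | c1ccccc1COc1ccc2c(c1)O[C@H](c1ccc(OCc3ccccc3)c(OCc3ccccc3)c1)[C@H](O)[C@@H]2c1c(OCc3ccccc3)c(Br)c2c(c1OCc1ccccc1)C[C@H](O)[C@@H](c1ccc(OCc3ccccc3)c(OCc3ccccc3)c1)O2 | intermediate
15 | (2R,3R,4S)-2-(3,4-dihydroxyphenyl)-3,7-dihydroxychroman-4-yl bonded through C4 to C6 of (2R,3S)-catechin | Oc1ccc2c(c1)O[C@H](c1ccc(O)c(O)c1)[C@H](O)[C@@H]2c1c(O)cc2c(c1O)C[C@H](O)[C@@H](c1ccc(O)c(O)c1)O2 | target

## Step count and risks

Total step count: 9. Longest linear sequence: 7 steps (steps 1, 2, 3, 4, 7, 8, 9 from (+)-catechin); the alkene branch (steps 5 and 6) joins at step 7.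

**Step 7 (key step).** Three things are most likely to go wrong.
- Face selection may be poor. The alkene has no hydrogen-bond donor to anchor it to the chiral phosphate, and the boron residue at O1 may loosen the ion pair.
- The addition may become stepwise through a benzylic cation at C2, possibly bridged by the neighbouring acetoxy group, which would erode the cis C2/C3 relationship.
- The stabilised dioxaborin may ionise too early and be captured by unreacted phenol in a Friedel–Crafts reaction.

Fallback in known chemistry: 5, 9 and 10 are condensed under the established propionic acid conditions and benzodioxaborin 11 is isolated. Boron is removed by transesterification with propane-1,3-diol to give the free o-hydroxybenzhydrol F1 (both carbinol epimers). F1 then enters the established chiral phosphoric acid-catalysed dehydrative o-quinone methide [4+2] reaction with 8, with no boron present, and the route is rejoined at 13. Any face-isomeric cycloadduct F2 is a diastereomer and would be removed by chromatography at 13 or after step 8.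

**Step 4.** Conversion may be low at the hindered, bromine-deactivated C6, or a benzyl ether ortho to the new iminium group may be lost by chloride attack at the temperature required. Fallback: setting out from 3, iodination with N-iodosuccinimide (cat. CF3CO2H, MeCN) should give the 8-bromo-6-iodo compound F3. i-PrMgCl·LiCl (2.2 equiv, THF, −20 °C to 0 °C; the first equivalent deprotonates the hydroxyl) should effect selective iodine–magnesium exchange, and DMF then gives the hydroxy aldehyde F4. Acetylation (Ac2O, pyridine, DMAP) rejoins the route at 5.

**Step 6.** The Z geometry may be eroded by isomerisation of the enol ester at the metal or by acid, or the electron-rich arylalkyne may give some Markovnikov addition. Fallback: setting out from 7, rhodium-catalysed trans-hydroboration with pinacolborane ([Rh(cod)Cl]2, P(i-Pr)3, Et3N, cyclohexane, rt) should give the (Z)-alkenylboronate F5. Chan–Lam-type C–O coupling with acetic acid (Cu(OAc)2, Et3N, 4 Å MS, air, CH2Cl2, rt) with retention of alkene geometry rejoins the route at 8.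

**Step 9.** Debenzylation may stall through poisoning of palladium by amine and bromide, or, if the amine is consumed, HBr may open ring C or cleave the interflavan bond. Fallback: setting out from 14, bromine–lithium exchange (n-BuLi, 3.3 equiv, THF, −78 °C, after deprotonation of the two hydroxyls) and protonation with MeOH should give the debrominated diol F6. Amine-free hydrogenolysis (H2, Pd(OH)2/C, THF/MeOH) then arrives at 15.

## Further compounds

F1 | step 7 | [4-benzyloxy-2-hydroxyphenyl][(2R,3S)-3-O-acetyl-8-bromo-5,7,3',4'-tetra-O-benzylcatechin-6-yl]methanol, both carbinol epimers | OC(c1ccc(OCc2ccccc2)cc1O)c1c(OCc2ccccc2)c(Br)c2c(c1OCc1ccccc1)C[C@H](OC(C)=O)[C@@H](c1ccc(OCc3ccccc3)c(OCc3ccccc3)c1)O2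
F2 | step 7 | face isomer of 13 with upper (2S,3S,4R) all-cis ring C and lower (2R,3S) | c1ccccc1COc1ccc2c(c1)O[C@@H](c1ccc(OCc3ccccc3)c(OCc3ccccc3)c1)[C@@H](OC(C)=O)[C@H]2c1c(OCc3ccccc3)c(Br)c2c(c1OCc1ccccc1)C[C@H](OC(C)=O)[C@@H](c1ccc(OCc3ccccc3)c(OCc3ccccc3)c1)O2
F3 | step 4 | 8-bromo-6-iodo-5,7,3',4'-tetra-O-benzyl-(+)-catechin, (2R,3S) | O[C@H]1Cc2c(OCc3ccccc3)c(I)c(OCc3ccccc3)c(Br)c2O[C@@H]1c1ccc(OCc2ccccc2)c(OCc2ccccc2)c1
F4 | step 4 | 8-bromo-6-formyl-5,7,3',4'-tetra-O-benzyl-(+)-catechin, (2R,3S), 3-OH free | O[C@H]1Cc2c(OCc3ccccc3)c(C=O)c(OCc3ccccc3)c(Br)c2O[C@@H]1c1ccc(OCc2ccccc2)c(OCc2ccccc2)c1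
F5 | step 6 | (Z)-2-{2-[3,4-bis(benzyloxy)phenyl]ethenyl}-4,4,5,5-tetramethyl-1,3,2-dioxaborolane | CC1(C)OB(/C=C\c2ccc(OCc3ccccc3)c(OCc3ccccc3)c2)OC1(C)C
F6 | step 9 | debrominated hepta-O-benzyl dimer diol, upper (2R,3R,4S), lower (2R,3S) | c1ccccc1COc1ccc2c(c1)O[C@H](c1ccc(OCc3ccccc3)c(OCc3ccccc3)c1)[C@H](O)[C@@H]2c1c(OCc3ccccc3)cc2c(c1OCc1ccccc1)C[C@H](O)[C@@H](c1ccc(OCc3ccccc3)c(OCc3ccccc3)c1)O2
A1 | alternative 1 | diene: aryl 1-arylallyl ether with ortho 1-(catechin-6-yl)vinyl group, lower 3-O-TBS, 8-bromo | C=C[C@@H](c1ccc(OCc2ccccc2)c(OCc2ccccc2)c1)Oc1cc(OCc2ccccc2)ccc1C(=C)c1c(OCc2ccccc2)c(Br)c2c(c1OCc1ccccc1)C[C@H](O[Si](C)(C)C(C)(C)C)[C@@H](c1ccc(OCc3ccccc3)c(OCc3ccccc3)c1)O2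
A2 | alternative 1 | 2-aryl-4-(catechin-6-yl)-7-benzyloxy-2H-chromene, lower 3-O-TBS, 8-bromo | c1ccccc1COc1ccc2c(c1)O[C@H](c1ccc(OCc3ccccc3)c(OCc3ccccc3)c1)C=C2c1c(OCc3ccccc3)c(Br)c2c(c1OCc1ccccc1)C[C@H](O[Si](C)(C)C(C)(C)C)[C@@H](c1ccc(OCc3ccccc3)c(OCc3ccccc3)c1)O2
A3 | alternative 2 | acyclic alcohol: C2-OH free, C3-OBn, C4 bearing 2-bromo-4-benzyloxyphenyl and the 8-chloro-3-O-TBS catechin-6-yl group | O[C@H](c1ccc(OCc2ccccc2)c(OCc2ccccc2)c1)[C@H](OCc1ccccc1)[C@@H](c1ccc(OCc2ccccc2)cc1Br)c1c(OCc2ccccc2)c(Cl)c2c(c1OCc1ccccc1)C[C@H](O[Si](C)(C)C(C)(C)C)[C@@H](c1ccc(OCc3ccccc3)c(OCc3ccccc3)c1)O2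
A4 | alternative 2 | all-cis octa-O-benzyl 8-chloro 3-O-TBS dimer | c1ccccc1COc1ccc2c(c1)O[C@H](c1ccc(OCc3ccccc3)c(OCc3ccccc3)c1)[C@H](OCc1ccccc1)[C@@H]2c1c(OCc3ccccc3)c(Cl)c2c(c1OCc1ccccc1)C[C@H](O[Si](C)(C)C(C)(C)C)[C@@H](c1ccc(OCc3ccccc3)c(OCc3ccccc3)c1)O2
A5 | alternative 3 | ring D o-hydroxymethylphenol carrying the all-cis 3-O-benzyl upper unit | c1ccccc1COc1ccc2c(c1)O[C@H](c1ccc(OCc3ccccc3)c(OCc3ccccc3)c1)[C@H](OCc1ccccc1)[C@@H]2c1c(OCc2ccccc2)cc(O)c(CO)c1OCc1ccccc1
A6 | alternative 3 | (E)-2-[3,4-bis(benzyloxy)phenyl]ethenyl acetate | CC(=O)O/C=C/c1ccc(OCc2ccccc2)c(OCc2ccccc2)c1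
A7 | alternative 3 | octa-O-benzyl dimer with lower 3-O-acetate | c1ccccc1COc1ccc2c(c1)O[C@H](c1ccc(OCc3ccccc3)c(OCc3ccccc3)c1)[C@H](OCc1ccccc1)[C@@H]2c1c(OCc3ccccc3)cc2c(c1OCc1ccccc1)C[C@H](OC(C)=O)[C@@H](c1ccc(OCc3ccccc3)c(OCc3ccccc3)c1)O2
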